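**Plan**

- Numbering used throughout: ring A is C1(=CH2)–C2H2–C3H(OH)–C4H(Br)–C5Me2–C6(spiro) and ring B is C6–C7H2–C8H2–C9(OH)(CH2Cl)–C10(=O)–C11H2. The enabling feature is that C6 lies next to C1 (a ketone until the methylidene carbon is added) and C9/C10 carry neighbouring oxygens, so ring B is a 2-formyl ketone plus a methoxymethyl vinyl ketone in disguise.
- Retrosynthesis: the C9 chlorohydrin goes back to a spiro-epoxide (C9–O) on a C9 methylidene; ring A goes back to a dimedone vinylogous ester (cuts at the C1–CH2 carbon, C4–Br and C3–H); ring B is cut at C6–C7 (Michael) and C10=C11 (aldol condensation).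
- Forward: ring A comes from dimedone and is formylated at C6; one asymmetric Robinson-type spiroannulation closes ring B; ring B is then fixed in masked form (C9 methylenation, C10 dioxolane, C9 epoxide); ring A is transposed, brominated, reduced and its alkene moved to the exocyclic position; chloride opening and deketalisation finish.
- Stereochemistry: C6 from the chiral bifunctional amine catalyst in the Michael addition; C9 from axial delivery of oxygen to the C9 methylidene; C4 from bromination trans to the axial C7 arm (also the thermodynamic epimer); C3 from hydride attack anti to the axial C5 methyl.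

Key step: step 5

Assumption: the cupreidine-derived catalyst is taken to give the spiro configuration drawn for the key-step product; if the first run shows the opposite sense, the pseudo-enantiomeric cupreine catalyst is used and nothing else changes.

**Route**

Step 1
Reactants: 1 dimedone (5,5-dimethylcyclohexane-1,3-dione)
Product: 2 3-isobutoxy-5,5-dimethylcyclohex-2-en-1-one
Conditions: i-BuOH, p-TsOH (cat.), toluene, reflux, Dean–Stark
Reagents that add atoms: isobutanol CC(C)CO
Why: Acid-catalysed enol etherification of the symmetric 1,3-dione (vinylogous ester formation) driven by water removal; C2 becomes vinylic, so later enolisation next to the carbonyl can only occur at C6.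

Step 2
Reactants: 2 3-isobutoxy-5,5-dimethylcyclohex-2-en-1-one; 3 ethyl formate
Product: 4 6-(hydroxymethylene)-3-isobutoxy-5,5-dimethylcyclohex-2-en-1-one (chelated Z-enol of the 6-formyl ketone)
Conditions: LDA (2.2 equiv), THF, −78 °C; HCO2Et, −78 → 0 °C; 1 M HCl work-up
Reagents that add atoms: none
Why: Kinetic α′-deprotonation of the vinylogous ester at C6 followed by crossed Claisen formylation; the second equivalent of base holds the product as its enolate and stops proton exchange.

Step 3
Reactants: 5 methyl methoxyacetate
Product: 6 N,2-dimethoxy-N-methylacetamide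
Conditions: MeNH(OMe)·HCl, i-PrMgCl, THF, −20 → 0 °C
Reagents that add atoms: N,O-dimethylhydroxylamine hydrochloride CNOC.Cl
Why: Direct aminolysis of the ester by the magnesium amide of N,O-dimethylhydroxylamine (Weinreb amide formation).

Step 4
Reactants: 6 N,2-dimethoxy-N-methylacetamide
Product: 7 1-methoxybut-3-en-2-one
Conditions: CH2=CHMgBr, THF, 0 °C; inverse quench into cold 1 M HCl; used at once as a solution
Reagents that add atoms: vinylmagnesium bromide C=C[Mg]Br
Why: Weinreb ketone synthesis; the chelated tetrahedral intermediate stops at single addition, and the acidic inverse quench keeps the liberated amine from adding to the enone.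

Step 5
Reactants: 4 6-(hydroxymethylene)-3-isobutoxy-5,5-dimethylcyclohex-2-en-1-one; 7 1-methoxybut-3-en-2-one
Product: 10 (6S)-3-isobutoxy-10-methoxy-5,5-dimethylspiro[5.5]undeca-2,10-diene-1,9-dione, via keto aldehyde 8 (not isolated), via β-hydroxy ketone 9 (not isolated)
Conditions: O-(9-phenanthryl)cupreidine (10 mol %), toluene, −20 °C → rt; then p-TsOH·H2O (30 mol %), 4 Å MS, 60 °C
Reagents that add atoms: none
Why: The quinuclidine nitrogen of the catalyst deprotonates the chelated hydroxymethylene ketone while the 6′-OH binds the vinyl ketone, so the ion-paired enolate adds through C6 to form C6–C7 (Michael addition); the added acid then enolises the side-chain ketone toward the methoxymethyl carbon, which attacks the formyl group, and the aldol loses water to give the C10=C11 enol ether. The closest known chemistry is the cinchona-catalysed conjugate addition of α-substituted cyclic β-dicarbonyl compounds to vinyl ketones, joined to the classical spiroannulation of 2-formyl cycloalkanones. Ring B closes by a 6-(enolexo)-exo-trig aldol; enolisation toward C8 could only give a four-membered ring, so the closure is regiochemically unambiguous. C6 is the only lasting stereocentre and is set by the catalyst, which distinguishes the CMe2 flank from the enone flank of the planar enolate; being quaternary it cannot epimerise afterwards. The step needs C- rather than O-alkylation and survival of the formyl group: the formyl group makes the hindered C6 acidic enough for amine catalysis, and closing the ring with acid instead of hydroxide avoids retro-Claisen loss of the formyl carbon and retro-Michael erosion of the enantiomeric purity.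

Step 6
Reactants: 10 (6S)-3-isobutoxy-10-methoxy-5,5-dimethylspiro[5.5]undeca-2,10-diene-1,9-dione
Product: 11 (6S)-3-isobutoxy-10-methoxy-5,5-dimethyl-9-methylidenespiro[5.5]undeca-2,10-dien-1-one
Conditions: Ph3PCH3Br, KOt-Bu, THF, 0 °C → rt
Reagents that add atoms: methyltriphenylphosphonium bromide C[P+](c1ccccc1)(c1ccccc1)c1ccccc1.[Br-]
Why: Wittig methylenation of the C9 enone carbonyl; the C1 carbonyl is a hindered, electron-rich vinylogous ester and does not react, and putting carbon on C9 first lets oxygen be delivered to the planar centre afterwards.

Step 7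
Reactants: 11 (6S)-3-isobutoxy-10-methoxy-5,5-dimethyl-9-methylidenespiro[5.5]undeca-2,10-dien-1-one
Product: 12 10,10-(ethylenedioxy)-3-isobutoxy-5,5-dimethyl-9-methylidenespiro[5.5]undec-2-en-1-one (spiro centre unchanged)
Conditions: HOCH2CH2OH (5 equiv), PPTS (cat.), 4 Å MS, CH2Cl2, 0 °C → rt; Et3N quench
Reagents that add atoms: ethylene glycol OCCO
Why: Acid-catalysed transketalisation of the 2-methoxy diene: protonation at C11 gives an oxocarbenium ion at C10 that the diol captures, so C10 is masked as a dioxolane without passing through the free ketone and the C9 methylidene stays in place.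

Step 8
Reactants: 12 10,10-(ethylenedioxy)-3-isobutoxy-5,5-dimethyl-9-methylidenespiro[5.5]undec-2-en-1-one
Product: 13 spiro-epoxide of 12 (oxirane C9–O–CH2 with the oxygen on the ring-B face cis to C5 and trans to C1; C10 dioxolane and ring-A vinylogous ester unchanged)
Conditions: m-CPBA, CH2Cl2, 0 °C → rt
Reagents that add atoms: meta-chloroperoxybenzoic acid OOC(=O)c1cccc(Cl)c1
Why: Prilezhaev epoxidation of the isolated 1,1-disubstituted alkene (the push–pull alkene of the vinylogous ester is inert); ring B sits in the chair with the CMe2 arm (C5) equatorial and the sp2 C1 arm axial, and the peracid should enter along the axial direction at C9, away from the axial dioxolane oxygen on C10, so that the new C9–O bond is cis to C5 and trans to C1 as in the target.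

Step 9
Reactants: 14 (tributylstannyl)methanol
Product: 15 tributyl{[(4-methoxybenzyl)oxy]methyl}stannane
Conditions: NaH, PMBCl, Bu4NI (cat.), THF–DMF, 0 °C → rt
Reagents that add atoms: 4-methoxybenzyl chloride COc1ccc(CCl)cc1
Why: Williamson etherification of the stannyl carbinol gives the precursor of a protected hydroxymethyl carbanion.

Step 10
Reactants: 13 spiro-epoxide of 12; 15 tributyl{[(4-methoxybenzyl)oxy]methyl}stannane
Product: 17 ring-A enone C1(CH2OPMB)=C2H–C3(=O)–C4H2 (ring B as in 13; spiro centre unchanged), via tertiary alcohol 16 (not isolated)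
Conditions: 15, n-BuLi, THF, −78 °C; CeCl3, −78 °C; then 13, −78 → −40 °C; then aq. AcOH (pH ≈ 3), THF, 0 °C → rt
Reagents that add atoms: water O
Why: Stork–Danheiser sequence: the α-alkoxymethyl organocerium reagent (from tin–lithium exchange) adds to the vinylogous ester carbonyl C1, then mild acid ionises the tertiary allylic carbinol, water adds at C3 and isobutanol is lost, which moves the carbonyl to C3 and leaves C1 bearing the future methylidene carbon; the epoxide and the dioxolane are both slowed toward acid by their neighbouring oxygen substituents and should survive pH 3.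

Step 11
Reactants: 17 ring-A enone C1(CH2OPMB)=C2H–C3(=O)–C4H2
Product: 19 4-bromo enone (Br on C4 trans to C7 and cis to C11; otherwise as 17), via silyl dienol ether 18 (not isolated)
Conditions: LDA, THF, −78 °C; TMSCl; then NBS, −78 °C
Reagents that add atoms: N-bromosuccinimide O=C1CCC(=O)N1Br
Why: Kinetic α′-enolisation at C4 (C2 is vinylic and the γ-CH2O protons are removed more slowly), silylation and bromination of the cross-conjugated silyl dienol ether; NBS should enter anti to the C7 arm, which is axial on ring A, so bromine ends equatorial and trans to C7, and the same epimer is the more stable one if equilibration through the enol is needed.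

Step 12
Reactants: 19 4-bromo enone
Product: 20 allylic alcohol (C3–OH cis to the C4 bromine; PMB ether, epoxide and dioxolane retained)
Conditions: DIBAL-H, CH2Cl2, −78 °C; Rochelle salt work-up
Reagents that add atoms: none
Why: 1,2-Reduction of the enone carbonyl by DIBAL-H; the axial methyl on C5 blocks one face of C3, so hydride arrives from the other side and the hydroxyl forms cis to the equatorial C4 bromine, the relation required in the target.

Step 13
Reactants: 20 allylic alcohol PMB ether
Product: 21 diol (as 20 with C1–CH2OH free)
Conditions: DDQ, CH2Cl2–pH 7 buffer, 0 °C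
Reagents that add atoms: none
Why: Oxidative cleavage of the p-methoxybenzyl ether by DDQ (hydride abstraction, then hydrolysis of the oxocarbenium ion) frees the primary allylic alcohol under buffered conditions that leave the epoxide, dioxolane and bromohydrin untouched.

Step 14
Reactants: 21 diol
Product: 24 C1-methylidene epoxy ketal (ring A as in the target; ring B as in 13), via sulfonyl hydrazine 22 (not isolated), via allylic diazene 23 (not isolated)
Conditions: PPh3, DEAD, 2-nitrobenzenesulfonylhydrazide (NBSH), N-methylmorpholine, −35 → 23 °C
Reagents that add atoms: none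
Why: Myers reductive 1,3-transposition: Mitsunobu displacement of the primary allylic alcohol by NBSH, loss of arenesulfinic acid to the monoalkyl diazene and retro-ene loss of N2 deliver hydrogen to C2 and move the double bond regiospecifically to the exocyclic C1=CH2 position, without acid or base that could touch the bromohydrin or the epoxide; the hindered secondary C3 alcohol should not compete.

Step 15
Reactants: 24 C1-methylidene epoxy ketal
Product: 26 (3S,4R,6R,9S)-4-bromo-9-(chloromethyl)-3,9-dihydroxy-5,5-dimethyl-1-methylidenespiro[5.5]undecan-10-one (target; route numbering), via chlorohydrin ketal 25 (not isolated)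
Conditions: LiCl, AcOH, THF, rt; then 2 M aq. HCl, rt
Reagents that add atoms: lithium chloride [Li+].[Cl-]; water O
Why: Chloride opens the spiro-epoxide by SN2 attack at its primary carbon (the C9–O bond and the C9 configuration are kept, giving the tertiary chlorohydrin), and aqueous acid then hydrolyses the dioxolane, helped by relief of its 1,3-diaxial contact with the C1 arm, to unveil the C10 ketone under conditions mild enough for the exocyclic alkene.

**Compound list**

1 | dimedone (5,5-dimethylcyclohexane-1,3-dione) | CC1(C)CC(=O)CC(=O)C1 | starting material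
2 | 3-isobutoxy-5,5-dimethylcyclohex-2-en-1-one | CC(C)COC1=CC(=O)CC(C)(C)C1 | intermediate
3 | ethyl formate | CCOC=O | starting material
4 | 6-(hydroxymethylene)-3-isobutoxy-5,5-dimethylcyclohex-2-en-1-one (Z, chelated enol) | O/C=C1\C(=O)C=C(OCC(C)C)CC1(C)C | intermediate
5 | methyl methoxyacetate | COCC(=O)OC | starting material
6 | N,2-dimethoxy-N-methylacetamide | COCC(=O)N(C)OC | intermediate
7 | 1-methoxybut-3-en-2-one | C=CC(=O)COC | intermediate
8 | (R)-4-isobutoxy-1-(4-methoxy-3-oxobutyl)-6,6-dimethyl-2-oxocyclohex-3-ene-1-carbaldehyde (Michael adduct; not isolated) | O=C1C=C(OCC(C)C)CC(C)(C)[C@@]1(C=O)CCC(=O)COC | intermediate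
9 | 11-hydroxy-3-isobutoxy-10-methoxy-5,5-dimethylspiro[5.5]undec-2-ene-1,9-dione (aldol; spiro centre as in 10; C10/C11 epimers; not isolated) | O=C1C=C(OCC(C)C)CC(C)(C)[C@@]12CCC(=O)C(OC)C2O | intermediate
10 | (6S)-3-isobutoxy-10-methoxy-5,5-dimethylspiro[5.5]undeca-2,10-diene-1,9-dione | O=C1C=C(OCC(C)C)CC(C)(C)[C@@]12CCC(=O)C(OC)=C2 | intermediate
11 | (6S)-3-isobutoxy-10-methoxy-5,5-dimethyl-9-methylidenespiro[5.5]undeca-2,10-dien-1-one | O=C1C=C(OCC(C)C)CC(C)(C)[C@@]12CCC(=C)C(OC)=C2 | intermediate
12 | 10,10-(ethylenedioxy)-3-isobutoxy-5,5-dimethyl-9-methylidenespiro[5.5]undec-2-en-1-one (spiro centre unchanged) | O=C1C=C(OCC(C)C)CC(C)(C)[C@@]12CCC(=C)C3(OCCO3)C2 | intermediate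
13 | spiro-epoxide of 12 (C9 oxirane, oxygen cis to C5 and trans to C1 on ring B) | O=C1C=C(OCC(C)C)CC(C)(C)[C@@]12CC[C@@]3(CO3)C4(OCCO4)C2 | intermediate
14 | (tributylstannyl)methanol | CCCC[Sn](CCCC)(CCCC)CO | starting material
15 | tributyl{[(4-methoxybenzyl)oxy]methyl}stannane | CCCC[Sn](CCCC)(CCCC)COCc1ccc(OC)cc1 | intermediate
16 | C1 adduct of 13: tertiary alcohol C1(OH)(CH2OPMB) with the C2=C3 isobutyl enol ether intact (C1 epimers; not isolated) | OC1(COCc2ccc(OC)cc2)C=C(OCC(C)C)CC(C)(C)[C@@]13CC[C@@]4(CO4)C5(OCCO5)C3 | intermediate
17 | ring-A enone C1(CH2OPMB)=C2H–C3(=O)–C4H2; ring B with C9 epoxide and C10 dioxolane | COc1ccc(COCC2=CC(=O)CC(C)(C)[C@@]23CC[C@@]4(CO4)C5(OCCO5)C3)cc1 | intermediate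
18 | 3-trimethylsilyloxy-1,3-diene of 17 (C1=C2 and C3=C4; not isolated) | COc1ccc(COCC2=CC(O[Si](C)(C)C)=CC(C)(C)[C@@]23CC[C@@]4(CO4)C5(OCCO5)C3)cc1 | intermediate
19 | 4-bromo enone: as 17 with Br on C4 trans to C7 (cis to C11) | COc1ccc(COCC2=CC(=O)[C@H](Br)C(C)(C)[C@@]23CC[C@@]4(CO4)C5(OCCO5)C3)cc1 | intermediate
20 | allylic alcohol: as 19 with C3–OH cis to the C4 bromine | COc1ccc(COCC2=C[C@H](O)[C@H](Br)C(C)(C)[C@@]23CC[C@@]4(CO4)C5(OCCO5)C3)cc1 | intermediate
21 | diol: as 20 with C1–CH2OH free | OCC1=C[C@H](O)[C@H](Br)C(C)(C)[C@@]12CC[C@@]3(CO3)C4(OCCO4)C2 | intermediate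
22 | N-allyl-N-(2-nitrobenzenesulfonyl)hydrazine from 21 (C1–CH2–N(NH2)SO2Ar; not isolated) | NN(CC1=C[C@H](O)[C@H](Br)C(C)(C)[C@@]12CC[C@@]3(CO3)C4(OCCO4)C2)S(=O)(=O)c1ccccc1[N+](=O)[O-] | intermediate
23 | allylic diazene from 22 (C1–CH2–N=NH; not isolated) | N=NCC1=C[C@H](O)[C@H](Br)C(C)(C)[C@@]12CC[C@@]3(CO3)C4(OCCO4)C2 | intermediate
24 | C1-methylidene epoxy ketal: ring A as in the target; ring B with C9 epoxide and C10 dioxolane | C=C1C[C@H](O)[C@H](Br)C(C)(C)[C@@]12CC[C@@]3(CO3)C4(OCCO4)C2 | intermediate
25 | chlorohydrin ketal: as 24 with C9(OH)(CH2Cl); C10 dioxolane (not isolated) | C=C1C[C@H](O)[C@H](Br)C(C)(C)[C@@]12CC[C@@](O)(CCl)C3(OCCO3)C2 | intermediate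
26 | (3S,4R,6R,9S)-4-bromo-9-(chloromethyl)-3,9-dihydroxy-5,5-dimethyl-1-methylidenespiro[5.5]undecan-10-one (route numbering) | C=C1C[C@H](O)[C@H](Br)C(C)(C)[C@@]12CC[C@@](O)(CCl)C(=O)C2 | target

**Count**

Total steps: 15. Longest linear sequence: 12 (steps 1, 2, 5–8, 10–15).

**Steps most likely to fail**

Step 5. The conjugate addition may be slow at the hindered C6, which lies next to the gem-dimethyl carbon, and the catalyst may discriminate the two enolate faces poorly, so conversion or enantiomeric purity could fall short. Fallback: resolution in place of catalytic enantiocontrol. Setting out from 4 and 7, the Michael addition is run with catalytic triethylamine and the ring is closed with p-TsOH as in the main step; this passes through the racemic keto aldehyde F1 and the racemic aldol F2 to the racemic spiro enone F3. Preparative chromatography of F3 on a chiral stationary phase (SFC) then supplies the (S)-enantiomer, which is 10, and the route continues at step 6.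

Step 8. The peracid may deliver oxygen to the C9 methylidene with poor facial selectivity, giving the C9 epimer alongside the desired epoxide. Fallback: build the same epoxide from the carbonyl side, where the stereochemical rule is independent of the alkene's facial bias. Setting out from 12, the exocyclic alkene is cleaved (OsO4 cat., NaIO4, 2,6-lutidine, dioxane–water) to the C9 ketone with the C10 dioxolane in place, the keto ketal F4. Dimethylsulfoxonium methylide (Me3S(O)I, NaH, DMSO) then adds reversibly, so the new C–CH2 bond settles in the equatorial position and ring closure leaves the C–O bond axial (Corey–Chaykovsky epoxidation under thermodynamic control). This is 13, and the route continues at step 10.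

Step 10. Ionisation of the tertiary carbinol may be incomplete at the mild acidity that the epoxide tolerates, so that the material stalls before the carbonyl transposition, or the epoxide may open if the acidity is raised. Fallback: replace protic activation by a leaving group. Setting out from 13 and 15, the same organocerium addition is quenched with acetic anhydride instead of acid to give the tertiary allylic acetate F5. Stirring F5 in aqueous acetone buffered with NaHCO3 lets it ionise without added acid (SN1′ solvolysis through the alkoxy-stabilised allyl cation); water adds at C3 and isobutanol is lost, giving 17, and the route continues at step 11.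

Further compounds
F1 | step 5 | racemic keto aldehyde (racemate of 8) | O=C1C=C(OCC(C)C)CC(C)(C)C1(C=O)CCC(=O)COC
F2 | step 5 | racemic aldol (racemate of 9, all diastereomers) | O=C1C=C(OCC(C)C)CC(C)(C)C12CCC(=O)C(OC)C2O
F3 | step 5 | racemic spiro enone (racemate of 10) | O=C1C=C(OCC(C)C)CC(C)(C)C12CCC(=O)C(OC)=C2
F4 | step 8 | keto ketal: 10,10-(ethylenedioxy)-3-isobutoxy-5,5-dimethylspiro[5.5]undec-2-ene-1,9-dione (spiro centre as in 12) | O=C1C=C(OCC(C)C)CC(C)(C)[C@@]12CCC(=O)C3(OCCO3)C2
F5 | step 10 | tertiary allylic acetate: C1(OAc)(CH2OPMB) adduct of 13 (C1 epimers) | CC(=O)OC1(COCc2ccc(OC)cc2)C=C(OCC(C)C)CC(C)(C)[C@@]13CC[C@@]4(CO4)C5(OCCO5)C3
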